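## The problem

The target 16 is a 2,3-trans flavanonol ether. A chroman-4-one (ring C) is fused to a ring A carrying methoxy groups at C5, C6 and C7; the 3,5-dihydroxy-4-methoxyphenyl ring B sits at C2 and a methoxy group at C3. Rings A and B are flat, achiral and cheap. The difficulty lies in the bridge O1–C2–C3–C4 and in its two links to ring A, O1–C8a and C4–C4a.

The two stereocentres, C2 (R) and C3 (R), are adjacent and trans. C3 is alpha to the C4 ketone and can be equilibrated, and the trans isomer with both substituents equatorial is the stable one, so C2 can correct C3. Nothing corrects C2: it is a benzylic ether carbon beta to the ketone and is lost by base-induced ring opening to the chalcone (E1cB through the C3 enolate) or by acid ionisation. Absolute configuration must therefore be introduced at C2 by a catalyst and then kept away from strong base, strong acid and forcing hydrogenation.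

Five of the seven oxygen substituents are methyl ethers and two are free phenols. A late methylation could not distinguish a C3 hydroxyl from the phenols, so the C3 methoxy group has to arrive with a building block. The phenols have to travel under groups that leave under neutral conditions, since Lewis acids would also strip the C5 methyl ether next to the carbonyl.

The enabling feature is that C2, C3 and C4 form an anti alpha-methoxy-beta-oxy carbonyl unit. With C4 as an ester and C2 as a ketone, C3 lies between two carbonyl groups and epimerises freely. One reduction of the C2 ketone under dynamic kinetic resolution can then fix both centres at once.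

## Retrosynthesis

**16 to 15.** The two phenolic O–H bonds of ring B are traced back to benzyl ethers. Hydrogenolysis needs neither base, which would open ring C of the beta-aryloxy ketone, nor a Lewis acid, which would attack the C5 methyl ether. 15 has the full skeleton but no acidic hydrogen. The forward step must spare the benzylic C2–O1 bond and the ketone.

**15 to 13 (through 14).** Ring C is opened at O1–C8a, with fluorine on C8a and the C2 oxygen as a triethylsilyl ether. The neighbouring cut at O1–C2 would have a ring A phenol displace an activated C2 hydroxyl with inversion at an electron-rich benzylic carbon, where ionisation and elimination compete. Cutting O1–C8a never breaks the C2–O bond, so both stereocentres are spectators. 13 is acyclic. The forward reaction asks that the alkoxide of 14 attack the fluoroarene, activated only by the ortho ketone, faster than it fragments by retro-aldol cleavage.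

**13 to 8 and 11 (through 12).** The C4–C4a bond is cut to the N-methoxy-N-methylamide 8 and the aryllithium 12 made from 11. A Friedel–Crafts acylation would form the same bond but needs acid on a benzylic ether. Fluoroarene 11 has only two C–H bonds, equivalent and each flanked by F and OMe, so only one aryllithium can form. The cut splits the target into ring A (11) and ring B with the chain (8). The forward step must run at −78 °C, where 12 keeps its fluorine, and must stop at the ketone.

**8 to 7 to 6.** These are functional group changes only. The amide is made first on the free alcohol, whose magnesium alkoxide guards against enolisation and elimination, and the alcohol is silylated afterwards. Triethylsilyl is chosen because fluoride removes it at 0 °C.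

**6 to 5 (key).** The C3–H bond of the carbinol is cut, giving the racemic keto ester 5. C1, C2 and C3 of the propanoate become C4, C3 and C2 of the chromanone. The neighbouring cuts are weaker:
- A glycolate aldol reaction forming C2–C3 needs a stoichiometric auxiliary and reaches the anti isomer less readily than the syn.
- Dihydroxylation of the cinnamate gives the syn diol and then requires selective O-methylation.
- Ruthenium transfer hydrogenation of alpha-alkoxy beta-keto esters under dynamic resolution is recalled to favour the syn isomer.

An enzyme's choice of alpha-epimer is independent of its choice of ketone face, so the anti isomer is within reach. 5 has no fixed stereocentre. The forward reaction must combine fast epimerisation at C2 with reduction of one epimer on one face.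

**5 to 2 and 3 (through 4); 2 to 1.** The bond between the ring B carbonyl carbon and the alpha-carbon is cut by a crossed Claisen condensation. Methyl methoxyacetate 3 brings the C3 methoxy group, and benzylation of the commercial ester 1 gives 2. Both fragments are simple esters. The forward step must favour acylation by the non-enolisable benzoate over self-condensation of 3.

**11 to 10 to 9.** The C–F bond is traced to a C–N bond. Diazotisation and fluorodediazoniation of 3,4,5-trimethoxyaniline 9 put fluorine exactly where ring closure needs it.

## Roads not taken

**Alternative 1:** Ring A is taken apart across C4a–C8a, C5–C6 and C8–C8a into 2,3-dimethoxycyclobut-2-en-1-one A2 and the chain-bearing methoxyalkyne A3. On heating, A2 opens to a vinylketene, which adds to the alkyne in a [2+2] sense. A 4π opening and a 6π closure then deliver the phenol A1.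
- Merits: the polarity of ketene and alkynyl ether fixes the substitution pattern, and the C8a phenol appears where ring C must close.
- Weak points: ring A is the one part of the target that can be bought with all three methoxy groups in place. A3 must already hold both stereocentres, which the annulation does nothing to set, plus an extra C4 carbinol to be oxidised later. A2 needs its own multistep preparation. Ring C would close from A1 by phenol displacement at C2 with inversion at an electron-rich benzylic carbon.
- Comparison: this road avoids the nucleophilic substitution on an electron-rich fluoroarene and the free beta-alkoxy ketone 14, which is a real advantage. The chosen plan sets against it a purchased ring A, a shorter sequence and a key step that solves the stereochemical problem.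

**Alternative 2:** The C3–O bond is cut. Flavanone 3-hydroxylase, a non-haem iron dioxygenase, removes the C3 hydrogen anti to the C2 aryl group of the (2S)-flavanone A5 and returns hydroxyl to the same face, giving A4.
- Merits: the route is biomimetic, C2 directs C3 to the trans product, and no protecting groups are needed on A5.
- Weak points: A5 must be enantiopure, so the uncorrectable centre C2 is not set by the key step, and flavanones racemise through the chalcone. The enzyme's natural substrates carry free hydroxyls on ring A and at C4', which the fully methylated A5 lacks. After hydroxylation the C3 hydroxyl of A4 must be methylated beside two more acidic phenols, which calls for protection or a second selective enzyme.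
- Comparison: this road is shorter after the ring system exists and installs oxygen by C–H oxidation, which the chosen plan cannot match. The chosen plan brings the C3 methoxy group in with 3, sets C2 and C3 together, and uses an enzyme class with broad commercial panels for aryl keto esters.

**Alternative 3:** O1–C8a and C4–C4a are cut together. Fluoride releases the aryne from the silyl triflate A7. The C3 hydroxyl of the hydroxy ester 6 adds at the aryne carbon remote from the methoxy group, and the aryl anion attacks the ester to give A6, which is identical with 15.
- Merits: it uses the same hydroxy ester 6 and is therefore compatible with the enzymatic idea. It would replace steps 4, 5, 8 and 9 by one operation. The methoxy group polarises the aryne in the right sense. No beta-alkoxy ketone is exposed to base.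
- Weak points: with an aliphatic alcohol, the aryl anion is expected to take the hydroxyl proton in competition with acylation, which leaves the open aryl ether. Annulations of this kind are established for phenolic partners. A second aryne can add to the product. A7 needs about three steps from a phenol, against two for 11.
- Comparison: this road is shorter by two or three steps and is better in that respect. The chosen plan sets against it that each of its C–C and C–O bond formations is an established reaction on its substrate class. The step 9 fallback below adopts the same bond order with known reactions.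

Key step: step 3

Assumption: a ketoreductase with the stated selectivity is taken from a commercial panel by screening; the route fixes the selectivity it must have, not its identity.

## Route

Step 1
Reactants: 1 methyl 3,5-dihydroxy-4-methoxybenzoate
Product: 2 methyl 3,5-bis(benzyloxy)-4-methoxybenzoate
Conditions: BnBr, K2CO3, DMF, 60 °C
Reagents that add atoms: benzyl bromide, BrCc1ccccc1
Why: Williamson etherification of the two phenoxides, the only acidic sites; the methyl ester is inert to K2CO3 and the 4-methoxy group is already present, so no regiochemical question arises.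

Step 2
Reactants: 2 methyl 3,5-bis(benzyloxy)-4-methoxybenzoate; 3 methyl methoxyacetate
Product: 5 methyl 3-[3,5-bis(benzyloxy)-4-methoxyphenyl]-2-methoxy-3-oxopropanoate (racemic), via lithium enolate of methyl methoxyacetate 4 (not isolated)
Conditions: 3 (2.5 equiv), LiN(i-Pr)2 (2.5 equiv), THF, −78 °C; then 2, −78 → −20 °C; 1 M HCl
Reagents that add atoms: none
Why: Crossed Claisen condensation: 3 is enolised completely at −78 °C before the non-enolisable benzoate 2 is added, so 2 is the only electrophile, and deprotonation of the product by a second equivalent of 4 makes the acylation irreversible. The product is racemic at C2, which is what step 3 requires.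

Step 3
Reactants: 5 methyl 3-[3,5-bis(benzyloxy)-4-methoxyphenyl]-2-methoxy-3-oxopropanoate (racemic)
Product: 6 methyl (2R,3R)-3-[3,5-bis(benzyloxy)-4-methoxyphenyl]-3-hydroxy-2-methoxypropanoate
Conditions: ketoreductase (Si-face selective at the ketone, (2R)-epimer selective), NADP+ (cat.), i-PrOH/DMSO/KH2PO4–K2HPO4 buffer pH 7.0 (2:1:7), 30 °C
Reagents that add atoms: none
Why: An NADPH-dependent ketoreductase transfers the C4 hydride of the dihydronicotinamide to the aryl ketone carbon of 5 while an active-site acid protonates the oxygen, and the same enzyme oxidises isopropanol to acetone to return NADPH. The closest known reaction type is the ketoreductase-catalysed dynamic reductive kinetic resolution of alpha-substituted beta-keto esters, for which aryl ketones with alpha-alkyl, alpha-halo and alpha-amido groups are standard substrates. No ring is closed and no skeletal bond is formed; the only new bond is C3–H. C3, the later C2 of the chromanone, is set by the facial selectivity of the enzyme: hydride delivery to the Si face of the ketone gives the (3R) carbinol. C2, the later C3, is set by the enzyme's choice between the alpha-epimers: only (2R)-5 binds productively, and (2S)-5 returns to the racemate through the enol because the C2–H lies between ketone and ester and exchanges in neutral buffer faster than the slow epimer is reduced. The step needs anti (2R,3R) selection among four stereoisomers and reduction of the ketone, not the ester; the first is secured by the choice of enzyme, the second is inherent to the enzyme class, and the substrate supplies the dynamic part through its acidic C2–H. Once reduced, 6 has lost that acidity and is configurationally stable under the conditions. Isopropanol and DMSO keep the lipophilic dibenzyl ether in solution.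

Step 4
Reactants: 6 methyl (2R,3R)-3-[3,5-bis(benzyloxy)-4-methoxyphenyl]-3-hydroxy-2-methoxypropanoate
Product: 7 (2R,3R)-3-[3,5-bis(benzyloxy)-4-methoxyphenyl]-3-hydroxy-N,2-dimethoxy-N-methylpropanamide
Conditions: MeNH(OMe)·HCl, i-PrMgCl, THF, −20 → 0 °C; aq. NH4Cl
Reagents that add atoms: N,O-dimethylhydroxylamine hydrochloride, CNOC.Cl
Why: Aminolysis of the methyl ester by the chloromagnesium amide of N,O-dimethylhydroxylamine (Weinreb amide formation from an ester); the hydroxyl is carried as its magnesium alkoxide, which disfavours enolisation at C2 and beta-elimination, so both stereocentres are retained.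

Step 5
Reactants: 7 (2R,3R)-3-[3,5-bis(benzyloxy)-4-methoxyphenyl]-3-hydroxy-N,2-dimethoxy-N-methylpropanamide
Product: 8 (2R,3R)-3-[3,5-bis(benzyloxy)-4-methoxyphenyl]-N,2-dimethoxy-N-methyl-3-(triethylsilyloxy)propanamide
Conditions: Et3SiCl, imidazole, DMF, 0 °C → rt
Reagents that add atoms: chlorotriethylsilane, CC[Si](Cl)(CC)CC
Why: Silylation of the secondary benzylic alcohol with a silyl chloride and imidazole; the triethylsilyl ether masks the hydroxyl against the aryllithium of step 8 and is labile enough for fluoride cleavage at 0 °C in step 9.

Step 6
Reactants: 9 3,4,5-trimethoxyaniline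
Product: 10 3,4,5-trimethoxybenzenediazonium tetrafluoroborate
Conditions: NaNO2, 48% aq. HBF4, 0 °C; filter, dry
Reagents that add atoms: sodium nitrite, [Na+].[O-]N=O; tetrafluoroboric acid, [H+].F[B-](F)(F)F
Why: Diazotisation of the primary arylamine by nitrous acid in tetrafluoroboric acid; the sparingly soluble arenediazonium tetrafluoroborate precipitates and is collected.

Step 7
Reactants: 10 3,4,5-trimethoxybenzenediazonium tetrafluoroborate
Product: 11 5-fluoro-1,2,3-trimethoxybenzene
Conditions: PhCl, reflux
Reagents that add atoms: none
Why: Balz–Schiemann fluorodediazoniation: loss of N2 leaves an aryl cation–tetrafluoroborate ion pair that collapses to the aryl fluoride and BF3, so fluorine takes the position of the former nitrogen.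

Step 8
Reactants: 11 5-fluoro-1,2,3-trimethoxybenzene; 8 (2R,3R)-3-[3,5-bis(benzyloxy)-4-methoxyphenyl]-N,2-dimethoxy-N-methyl-3-(triethylsilyloxy)propanamide
Product: 13 (2R,3R)-3-[3,5-bis(benzyloxy)-4-methoxyphenyl]-1-(6-fluoro-2,3,4-trimethoxyphenyl)-2-methoxy-3-(triethylsilyloxy)propan-1-one, via (6-fluoro-2,3,4-trimethoxyphenyl)lithium 12 (not isolated)
Conditions: 11 (1.5 equiv), n-BuLi (1.45 equiv), THF, −78 °C; then 8, −78 °C; aq. NH4Cl
Reagents that add atoms: none
Why: Directed ortho-lithiation followed by Weinreb ketone synthesis: the only C–H bonds of 11 are two equivalent ones flanked by F and OMe, so lithiation is unambiguous, and the chelated tetrahedral adduct of the amide releases the ketone only on work-up. At −78 °C the ortho-fluoroaryllithium does not lose LiF and the C2–H of 8 is not removed, so the stereocentres pass unchanged.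

Step 9
Reactants: 13 (2R,3R)-3-[3,5-bis(benzyloxy)-4-methoxyphenyl]-1-(6-fluoro-2,3,4-trimethoxyphenyl)-2-methoxy-3-(triethylsilyloxy)propan-1-one
Product: 15 (2R,3R)-2-[3,5-bis(benzyloxy)-4-methoxyphenyl]-3,5,6,7-tetramethoxychroman-4-one, via free hydroxy ketone 14 (not isolated)
Conditions: n-Bu4NF, THF, 0 °C → rt
Reagents that add atoms: none
Why: Fluoride cleaves the Si–O bond and the ammonium alkoxide so formed closes ring C by intramolecular nucleophilic aromatic substitution (addition–elimination through a Meisenheimer adduct stabilised by the ortho ketone; six-membered ring). The C2–O bond of the carbinol is never broken, so C2 is retained, and the trans arrangement set in step 3 is also the thermodynamically favoured one.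

Step 10
Reactants: 15 (2R,3R)-2-[3,5-bis(benzyloxy)-4-methoxyphenyl]-3,5,6,7-tetramethoxychroman-4-one
Product: 16 (2R,3R)-2-(3,5-dihydroxy-4-methoxyphenyl)-3,5,6,7-tetramethoxychroman-4-one
Conditions: H2 (1 atm), 10% Pd on carbon, EtOAc/MeOH, rt
Reagents that add atoms: none
Why: Catalytic hydrogenolysis of the two benzyl aryl ethers; the methyl ethers are inert, and the hindered aryl ketone and the ring C2–O1 bond react far more slowly, so the reaction is stopped after uptake of two equivalents of H2.

## Compound list

1 | methyl 3,5-dihydroxy-4-methoxybenzoate | COC(=O)c1cc(O)c(OC)c(O)c1 | starting material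
2 | methyl 3,5-bis(benzyloxy)-4-methoxybenzoate | COC(=O)c1cc(OCc2ccccc2)c(OC)c(OCc2ccccc2)c1 | intermediate
3 | methyl methoxyacetate | COCC(=O)OC | starting material
4 | lithium enolate of methyl methoxyacetate (enolate geometry not defined) | COC=C(O[Li])OC | intermediate (not isolated)
5 | methyl 3-[3,5-bis(benzyloxy)-4-methoxyphenyl]-2-methoxy-3-oxopropanoate (racemic) | COC(=O)C(OC)C(=O)c1cc(OCc2ccccc2)c(OC)c(OCc2ccccc2)c1 | intermediate
6 | methyl (2R,3R)-3-[3,5-bis(benzyloxy)-4-methoxyphenyl]-3-hydroxy-2-methoxypropanoate | COC(=O)[C@H](OC)[C@H](O)c1cc(OCc2ccccc2)c(OC)c(OCc2ccccc2)c1 | intermediate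
7 | (2R,3R)-3-[3,5-bis(benzyloxy)-4-methoxyphenyl]-3-hydroxy-N,2-dimethoxy-N-methylpropanamide | CON(C)C(=O)[C@H](OC)[C@H](O)c1cc(OCc2ccccc2)c(OC)c(OCc2ccccc2)c1 | intermediate
8 | (2R,3R)-3-[3,5-bis(benzyloxy)-4-methoxyphenyl]-N,2-dimethoxy-N-methyl-3-(triethylsilyloxy)propanamide | CON(C)C(=O)[C@H](OC)[C@H](O[Si](CC)(CC)CC)c1cc(OCc2ccccc2)c(OC)c(OCc2ccccc2)c1 | intermediate
9 | 3,4,5-trimethoxyaniline | COc1cc(N)cc(OC)c1OC | starting material
10 | 3,4,5-trimethoxybenzenediazonium tetrafluoroborate | COc1cc(cc(OC)c1OC)[N+]#N.F[B-](F)(F)F | intermediate
11 | 5-fluoro-1,2,3-trimethoxybenzene | COc1cc(F)cc(OC)c1OC | intermediate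
12 | (6-fluoro-2,3,4-trimethoxyphenyl)lithium | COc1cc(F)c([Li])c(OC)c1OC | intermediate (not isolated)
13 | (2R,3R)-3-[3,5-bis(benzyloxy)-4-methoxyphenyl]-1-(6-fluoro-2,3,4-trimethoxyphenyl)-2-methoxy-3-(triethylsilyloxy)propan-1-one | COc1cc(F)c(c(OC)c1OC)C(=O)[C@H](OC)[C@H](O[Si](CC)(CC)CC)c1cc(OCc2ccccc2)c(OC)c(OCc2ccccc2)c1 | intermediate
14 | (2R,3R)-3-[3,5-bis(benzyloxy)-4-methoxyphenyl]-1-(6-fluoro-2,3,4-trimethoxyphenyl)-3-hydroxy-2-methoxypropan-1-one | COc1cc(F)c(c(OC)c1OC)C(=O)[C@H](OC)[C@H](O)c1cc(OCc2ccccc2)c(OC)c(OCc2ccccc2)c1 | intermediate (not isolated)
15 | (2R,3R)-2-[3,5-bis(benzyloxy)-4-methoxyphenyl]-3,5,6,7-tetramethoxychroman-4-one (2,3-trans) | COc1cc2c(c(OC)c1OC)C(=O)[C@H](OC)[C@@H](c1cc(OCc3ccccc3)c(OC)c(OCc3ccccc3)c1)O2 | intermediate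
16 | (2R,3R)-2-(3,5-dihydroxy-4-methoxyphenyl)-3,5,6,7-tetramethoxychroman-4-one (2,3-trans) | COc1cc2c(c(OC)c1OC)C(=O)[C@H](OC)[C@@H](c1cc(O)c(OC)c(O)c1)O2 | target

## Step count and least certain steps

Total: 10 steps. Longest linear sequence: 8 steps (1 → 2 → 5 → 6 → 7 → 8 → 13 → 15 → 16, steps 1–5 and 8–10). The ring A branch (steps 6 and 7) joins at step 8.

**Step 3 (key step).**
- Risk: slow turnover because the bulky, poorly water-soluble dibenzyl ether binds badly, or reduction of the wrong alpha-epimer so that a syn isomer accumulates. Either would erode the diastereomeric purity on which everything downstream depends.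
- Fallback: the stereodiad is set chemically and then corrected at the carbinol. It sets out from 5. Transfer hydrogenation with RuCl(p-cymene)[(R,R)-TsDPEN] in HCO2H/Et3N under dynamic resolution is expected to give the syn isomer, methyl (2R,3S)-3-[3,5-bis(benzyloxy)-4-methoxyphenyl]-3-hydroxy-2-methoxypropanoate F1. The ligand enantiomer is the one that the usual aryl ketone model assigns to the (3S) carbinol. Mitsunobu inversion at C3 with 4-nitrobenzoic acid, PPh3 and diisopropyl azodicarboxylate gives methyl (2R,3R)-3-[3,5-bis(benzyloxy)-4-methoxyphenyl]-2-methoxy-3-(4-nitrobenzoyloxy)propanoate F2. Methanolysis with K2CO3 in MeOH at 0 °C returns to the route at 6. Elimination to the cinnamate is the competitor to watch in both operations.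

**Step 9.**
- Risk: retro-aldol cleavage of the liberated beta-alkoxy ketone, or base-induced enolisation at C3 with ring opening. Ring closure may be slow because the fluorine is para to the C6 methoxy group and the carbonyl is twisted by two ortho substituents. The result would be stereochemical erosion at both centres.
- Fallback: O1–C8a is made before C4–C4a, so that no beta-alkoxy ketone meets base. It sets out from 5, which is reduced as in the fallback to step 3 to the syn ester F1. Mitsunobu etherification of F1 with commercial 3,4,5-trimethoxyphenol (PPh3, diisopropyl azodicarboxylate, inversion at C3) gives methyl (2R,3R)-3-[3,5-bis(benzyloxy)-4-methoxyphenyl]-2-methoxy-3-(3,4,5-trimethoxyphenoxy)propanoate F3. Saponification with LiOH in THF/H2O gives (2R,3R)-3-[3,5-bis(benzyloxy)-4-methoxyphenyl]-2-methoxy-3-(3,4,5-trimethoxyphenoxy)propanoic acid F4. Intramolecular Friedel–Crafts acylation ((CF3CO)2O, CH2Cl2, 0 °C) at either of the two equivalent positions ortho to the ether oxygen returns to the route at 15.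

**Step 8.**
- Risk: slow addition of the doubly ortho-substituted aryllithium to the hindered, dioxygenated amide at the low temperature that 12 requires. On warming, loss of LiF to the aryne, or deprotonation at C2 with elimination of silanolate, would take over.
- Fallback: the carbonyl is changed to the far more electrophilic aldehyde. It sets out from 8. Reduction with i-Bu2AlH in THF at −78 °C gives (2R,3R)-3-[3,5-bis(benzyloxy)-4-methoxyphenyl]-2-methoxy-3-(triethylsilyloxy)propanal F5. Addition of 12 at −78 °C gives (2S,3R)-3-[3,5-bis(benzyloxy)-4-methoxyphenyl]-1-(6-fluoro-2,3,4-trimethoxyphenyl)-2-methoxy-3-(triethylsilyloxy)propan-1-ol F6 as a mixture of C1 epimers. The change of the C2 descriptor is a matter of the priority rules only. Oxidation with Dess–Martin periodinane and NaHCO3 in CH2Cl2 returns to the route at 13.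

**Step 2.**
- Risk: self-condensation or thermal decay of the methoxyacetate enolate on warming, outrunning acylation by the electron-rich and only moderately electrophilic methyl benzoate.
- Fallback: the acyl donor is activated. It sets out from 2. Saponification with LiOH gives 3,5-bis(benzyloxy)-4-methoxybenzoic acid F7. Oxalyl chloride with catalytic DMF gives 3,5-bis(benzyloxy)-4-methoxybenzoyl chloride F8. F8 is added to two equivalents of 4 at −78 °C and returns to the route at 5.

## Further compounds

F1 | step 3 | methyl (2R,3S)-3-[3,5-bis(benzyloxy)-4-methoxyphenyl]-3-hydroxy-2-methoxypropanoate | COC(=O)[C@H](OC)[C@@H](O)c1cc(OCc2ccccc2)c(OC)c(OCc2ccccc2)c1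
F2 | step 3 | methyl (2R,3R)-3-[3,5-bis(benzyloxy)-4-methoxyphenyl]-2-methoxy-3-(4-nitrobenzoyloxy)propanoate | COC(=O)[C@H](OC)[C@H](OC(=O)c1ccc(cc1)[N+](=O)[O-])c1cc(OCc2ccccc2)c(OC)c(OCc2ccccc2)c1
F3 | step 9 | methyl (2R,3R)-3-[3,5-bis(benzyloxy)-4-methoxyphenyl]-2-methoxy-3-(3,4,5-trimethoxyphenoxy)propanoate | COC(=O)[C@H](OC)[C@H](Oc1cc(OC)c(OC)c(OC)c1)c1cc(OCc2ccccc2)c(OC)c(OCc2ccccc2)c1
F4 | step 9 | (2R,3R)-3-[3,5-bis(benzyloxy)-4-methoxyphenyl]-2-methoxy-3-(3,4,5-trimethoxyphenoxy)propanoic acid | OC(=O)[C@H](OC)[C@H](Oc1cc(OC)c(OC)c(OC)c1)c1cc(OCc2ccccc2)c(OC)c(OCc2ccccc2)c1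
F5 | step 8 | (2R,3R)-3-[3,5-bis(benzyloxy)-4-methoxyphenyl]-2-methoxy-3-(triethylsilyloxy)propanal | O=C[C@H](OC)[C@H](O[Si](CC)(CC)CC)c1cc(OCc2ccccc2)c(OC)c(OCc2ccccc2)c1
F6 | step 8 | (2S,3R)-3-[3,5-bis(benzyloxy)-4-methoxyphenyl]-1-(6-fluoro-2,3,4-trimethoxyphenyl)-2-methoxy-3-(triethylsilyloxy)propan-1-ol (C1 epimers) | COc1cc(F)c(c(OC)c1OC)C(O)[C@H](OC)[C@H](O[Si](CC)(CC)CC)c1cc(OCc2ccccc2)c(OC)c(OCc2ccccc2)c1
F7 | step 2 | 3,5-bis(benzyloxy)-4-methoxybenzoic acid | OC(=O)c1cc(OCc2ccccc2)c(OC)c(OCc2ccccc2)c1
F8 | step 2 | 3,5-bis(benzyloxy)-4-methoxybenzoyl chloride | ClC(=O)c1cc(OCc2ccccc2)c(OC)c(OCc2ccccc2)c1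
A1 | alternative 1 | 2-[(2R,3S)-3-[3,5-bis(benzyloxy)-4-methoxyphenyl]-1-(tert-butyldimethylsilyloxy)-2-methoxy-3-(triethylsilyloxy)propyl]-3,4,5-trimethoxyphenol | COc1cc(O)c(c(OC)c1OC)C(O[Si](C)(C)C(C)(C)C)[C@H](OC)[C@@H](O[Si](CC)(CC)CC)c1cc(OCc2ccccc2)c(OC)c(OCc2ccccc2)c1
A2 | alternative 1 | 2,3-dimethoxycyclobut-2-en-1-one | COC1=C(OC)C(=O)C1
A3 | alternative 1 | (4R,5S)-5-[3,5-bis(benzyloxy)-4-methoxyphenyl]-3-(tert-butyldimethylsilyloxy)-1,4-dimethoxy-5-(triethylsilyloxy)pent-1-yne | COC#CC(O[Si](C)(C)C(C)(C)C)[C@H](OC)[C@@H](O[Si](CC)(CC)CC)c1cc(OCc2ccccc2)c(OC)c(OCc2ccccc2)c1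
A4 | alternative 2 | (2R,3R)-2-(3,5-dihydroxy-4-methoxyphenyl)-3-hydroxy-5,6,7-trimethoxychroman-4-one | COc1cc2c(c(OC)c1OC)C(=O)[C@H](O)[C@@H](c1cc(O)c(OC)c(O)c1)O2
A5 | alternative 2 | (2S)-2-(3,5-dihydroxy-4-methoxyphenyl)-5,6,7-trimethoxychroman-4-one | COc1cc2c(c(OC)c1OC)C(=O)C[C@@H](c1cc(O)c(OC)c(O)c1)O2
A6 | alternative 3 | (2R,3R)-2-[3,5-bis(benzyloxy)-4-methoxyphenyl]-3,5,6,7-tetramethoxychroman-4-one (identical with 15) | COc1cc2c(c(OC)c1OC)C(=O)[C@H](OC)[C@@H](c1cc(OCc3ccccc3)c(OC)c(OCc3ccccc3)c1)O2
A7 | alternative 3 | 3,4,5-trimethoxy-2-(trimethylsilyl)phenyl trifluoromethanesulfonate | COc1cc(OS(=O)(=O)C(F)(F)F)c([Si](C)(C)C)c(OC)c1OC
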